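Count everything in one unit, the substrate charge: x is the share of it still free, b the reagent present on the same scale, so the north-east flask starts at x whole and b of 1.50.

| flask | substrate | reagent | temperature | remark | time |
|---|---|---|---|---|---|
| north-east | 20 mM | 30 mM | 5 °C | the very flask that is asked about, followed so far |  |
| west | 20 mM | 45 mM | 0 °C | run made earlier |  |
| flask | 20 mM | 30.0 mM | 5 °C |  | 10 h |

north-east run (percent of the substrate charged)

| time / h | single product / % |
|---|---|
| 1.33 | 45.2 |
| 2.50 | 50.8 |
| 4.00 | 54.2 |
| 5.00 | 54.9 |
| 6.00 | 55.5 |
| 8.00 | 56.4 |

west run (percent of the substrate charged)

| time / min | single product / % |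
|---|---|
| 8.00 | 15.1 |
| 15.0 | 23.0 |
| 20.0 | 27.3 |
| 30.0 | 33.5 |
| 40.0 | 38.0 |

(readings scatter by 0.3 percentage points)

- what is taken out of single product is counted as made
- additions bring no volume worth counting

1. single product, in percent of the substrate first charged, at 10 h
2. the remedy with the largest gain of single product, or "none" below 2 percentage points (spring / dusk / dawn / autumn / none)
3. single product present, with what was taken out counted in, in percent of the substrate first charged, after dusk
4. single product present, with what was taken out counted in, in percent of the substrate first charged, after autumn

- spring: at 10 h take out 90% of the single product then present, then wait 5.0 h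
- dusk: change nothing and wait 5.0 h more
- dawn: at 10 h add reagent, 50.0% of the amount charged, then wait 5.0 h
- autumn: at 10 h raise the temperature by 10 K, then wait 5.0 h

Why does the north-east flask stall? Counting reacted substrate as single product, its x reads 43.6% at 8.00 h, and on paper b should still be 0.936, yet the product barely climbs.

So where does the reagent go? In the west run, let s be the rate of loss of ln x, which follows the reagent present. It reads 0.0205 min⁻¹ over the first interval and 0.00701 min⁻¹ over the last, so 1/s rises from 48.8 min to 143 min. That is a gradient of 3.03.

Reagent destroying itself at second order gives such a rise, with gradient r + x/b. Here r, the selectivity factor, is the reagent lost to itself per reagent lost to substrate when x equals b. As x/b starts at 0.444 and climbs, this reading puts r below 2.58, and we take r = 2.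

How far can a given reagent carry? Each share of substrate converted costs one share of reagent plus r·b/x more. Summing this until b is nil, with r = 2, gives x·x/(x + b) from a starting x and b, which from the charge is 40.0%: this is the stop share, the x at which the reagent ends by our reckoning. So the north-east flask has 3.6 percentage points to come from its last reading by our reckoning, up to a ceiling of 60.0% single product, where the forecast puts a plateau of about 58 %.

What does new reagent buy? From the x of the last reading, the dawn addition taken by itself has a stop share of 16.0%, which is room for 28 points if the wait reaches it, far above the other remedies, which add no reagent and which we credit with the earlier room at most.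

The forecast gives 56.9% (56.4% to 57.5%) at the asked time, dawn as best, 57.4% (56.8% to 58.2%) after dusk and 57.6% (56.9% to 58.6%) after autumn, pointing “towards reagent destroying itself, roughly second order, at about twice the rate it reacts with substrate”.

The flask gives 56.0% at the asked time, dawn as best with a gain of 19 points in its wait of 5.0 h against the room of 28 points in our reckoning, 56.1% after dusk and 56.1% after autumn.

    2 reagent → homo dimer (k = 0.880 M⁻¹ min⁻¹, Ea = 40.0 kJ mol⁻¹)
    reagent + triple product → tetra adduct (k = 0.530 M⁻¹ min⁻¹, Ea = 57.0 kJ mol⁻¹)
    substrate + reagent → single product (k = 0.840 M⁻¹ min⁻¹, Ea = 47.0 kJ mol⁻¹)
    reagent + single product → bis adduct (k = 0.0500 M⁻¹ min⁻¹, Ea = 47.0 kJ mol⁻¹)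
    reagent + bis adduct → triple product (k = 0.230 M⁻¹ min⁻¹, Ea = 55.0 kJ mol⁻¹)
    (constants at 5 °C)

In the flask, the midpoint of the turnover up to the asked time fell at 0.161 h in the homo dimer step and at 0.388 h in the substrate step, and reagent stood at 1.09% of its charge at 5.00 h. After that single product went from 54.8% at 5.00 h to 56.0% at 10.0 h, with 42.3% of the substrate free against a stop share of 40.0%. For the neighbour charged with 12 mM of reagent the stop share is 62.5%, and that flask holds 63% free at 10.0 h.

(The earlier runs and the new flask were computed for substances that don't exist, and the scatter is random.)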